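## Retrosynthetic overview

1. Target 27 comes from triol 20 by functional-group changes only: the C3 CH2OH becomes the exocyclic methylene, O7 is angeloylated, and the allylic silyl ether becomes the enal.
2. Key disconnection: bonds C4–C5 and C6–C7 of the carbocycle (C3a, C4, C5, C6, C7, C7a). This ring holds two homoallylic alcohol units that share the C5–C6 bond, C4(OH)–C5–C(=CH2) and C7(O)–C6–CH=CH2. So C4 and C7 are the carbonyl carbons of a 1,4-dialdehyde, and C5–C6 is a vicinal double-allyl donor, the allylic 1,2-bis(boronate) 9.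
3. The dialdehyde partner 17 already carries the trans-fused lactone (C3a, C7a) and the C3 CH2OH. That CH2OH is cis to the C7a formyl group and holds it as a six-membered lactol, which fixes the order of the two allylations.
4. 17 comes from D-gulono-1,4-lactone (butenolide 13, conjugate vinyl addition with formaldehyde aldol, oxidative cleavage). 9 comes from 2-bromoallyl alcohol, propyne and a vinylboronate.
5. Ring order: lactone ring first (from the sugar), carbocycle second (key step).

Key step: step 11

Remark: ring positions are named as in octahydro-1-benzofuran-2-one (O1, C2, C3, C3a, C4, C5, C6, C7, C7a); lactol 17 is carried as its anomer mixture, which is harmless because the lactol carbon becomes C7.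

## Route

Step 1
Reactants: 1 2-bromoprop-2-en-1-ol
Product: 2 tert-butyl[(2-bromoprop-2-en-1-yl)oxy]dimethylsilane
Conditions: TBSCl, imidazole, DMF, 0 °C to rt
Reagents that add atoms: tert-butyldimethylsilyl chloride, CC(C)(C)[Si](C)(C)Cl
Why: Silylation of a primary allylic alcohol should protect the oxygen that ends as the aldehyde oxygen of the target.

Step 2
Reactants: 2 tert-butyl[(2-bromoprop-2-en-1-yl)oxy]dimethylsilane; 3 propyne
Product: 4 tert-butyldimethyl[(2-methylidenepent-3-yn-1-yl)oxy]silane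
Conditions: PdCl2(PPh3)2 (cat.), CuI (cat.), Et3N, THF, rt
Reagents that add atoms: none
Why: Sonogashira coupling of a 1,1-disubstituted vinyl bromide with a terminal alkyne should give the conjugated enyne without touching the silyl ether.

Step 3
Reactants: 4 tert-butyldimethyl[(2-methylidenepent-3-yn-1-yl)oxy]silane
Product: 6 tert-butyl{[(3E)-4-bromo-2-methylidenepent-3-en-1-yl]oxy}dimethylsilane, via alkenylzirconocene chloride 5 (not isolated)
Conditions: Cp2Zr(H)Cl, THF, rt; then NBS, 0 °C
Reagents that add atoms: N-bromosuccinimide, O=C1CCC(=O)N1Br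
Why: Syn-hydrozirconation of the internal alkyne should place zirconium on the methyl-bearing carbon (less hindered, distal to the alkene), and bromination of the C–Zr bond with retention should give the E bromide, whose geometry later fixes C4 relative to C5.

Step 4
Reactants: 7 2-ethenyl-4,4,5,5-tetramethyl-1,3,2-dioxaborolane
Product: 8 2,2',2''-(ethane-1,1,2-triyl)tris(4,4,5,5-tetramethyl-1,3,2-dioxaborolane)
Conditions: B2pin2, Pt(dba)2 (cat.), toluene, 50 °C
Reagents that add atoms: bis(pinacolato)diboron, CC1(C)OB(OC1(C)C)B1OC(C)(C)C(C)(C)O1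
Why: Platinum-catalysed syn-diboration of an alkenylboronate should give the 1,1,2-tris(boronate) with a geminal pair of boron groups.

Step 5
Reactants: 6 tert-butyl{[(3E)-4-bromo-2-methylidenepent-3-en-1-yl]oxy}dimethylsilane; 8 2,2',2''-(ethane-1,1,2-triyl)tris(4,4,5,5-tetramethyl-1,3,2-dioxaborolane)
Product: 9 tert-butyldimethyl{[(3E,5S)-4-methyl-2-methylidene-5,6-bis(4,4,5,5-tetramethyl-1,3,2-dioxaborolan-2-yl)hex-3-en-1-yl]oxy}silane
Conditions: Pd(OAc)2 (cat.), TADDOL-derived phosphoramidite (cat., the antipode that gives the S boronate), KOH, 1,4-dioxane/H2O, rt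
Reagents that add atoms: none
Why: Enantiotopic-group-selective Suzuki–Miyaura coupling of a geminal bis(boronate) with an alkenyl bromide should give the allylic 1,2-bis(boronate); the boron-bearing stereocentre is set by the chiral ligand and the alkene geometry is kept.

Step 6
Reactants: 10 D-gulono-1,4-lactone
Product: 11 5,6-O-isopropylidene-D-gulono-1,4-lactone
Conditions: 2-methoxypropene, TsOH·H2O (cat.), DMF, 0 °C
Reagents that add atoms: 2-methoxypropene, C=C(C)OC
Why: Kinetic acetalisation should take the terminal 5,6-diol and leave the cis-2,3-diol free.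

Step 7
Reactants: 11 5,6-O-isopropylidene-D-gulono-1,4-lactone
Product: 13 (5R)-5-[(4R)-2,2-dimethyl-1,3-dioxolan-4-yl]furan-2(5H)-one, via cyclic thionocarbonate 12 (not isolated)
Conditions: 1,1'-thiocarbonyldiimidazole, THF, reflux; then P(OMe)3, 110 °C
Reagents that add atoms: none
Why: Corey–Winter olefination of the cis-2,3-diol (stereospecific syn-elimination) should give the butenolide, and the ring stereocentre that becomes C7a is not involved.

Step 8
Reactants: 13 (5R)-5-[(4R)-2,2-dimethyl-1,3-dioxolan-4-yl]furan-2(5H)-one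
Product: 15 (3S,4R,5R)-5-[(4R)-2,2-dimethyl-1,3-dioxolan-4-yl]-4-ethenyl-3-(hydroxymethyl)oxolan-2-one, via bromomagnesium enolate 14 (not isolated)
Conditions: CH2=CHMgBr, CuBr·SMe2 (cat.), THF, −78 °C; then CH2O (gas), −78 to −30 °C; aq. NH4Cl
Reagents that add atoms: vinylmagnesium bromide, C=C[Mg]Br; formaldehyde, C=O
Why: Copper-catalysed conjugate addition should occur anti to the dioxolanyl group (sets the future C3a), and the aldol of the enolate with formaldehyde should occur anti to the new vinyl group (sets C3), giving the all-trans lactone.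

Step 9
Reactants: 15 (3S,4R,5R)-5-[(4R)-2,2-dimethyl-1,3-dioxolan-4-yl]-4-ethenyl-3-(hydroxymethyl)oxolan-2-one
Product: 16 (3S,4R,5R)-5-[(1R)-1,2-dihydroxyethyl]-4-ethenyl-3-(hydroxymethyl)oxolan-2-one
Conditions: AcOH/H2O (4:1), 40 °C
Reagents that add atoms: none
Why: Mild acid hydrolysis of the terminal acetonide should free the glycol while the five-membered lactone stays closed.

Step 10
Reactants: 16 (3S,4R,5R)-5-[(1R)-1,2-dihydroxyethyl]-4-ethenyl-3-(hydroxymethyl)oxolan-2-one
Product: 17 lactol form of (2R,3R,4S)-4-(hydroxymethyl)-5-oxooxolane-2,3-dicarbaldehyde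
Conditions: OsO4 (cat.), NaIO4, 2,6-lutidine, 1,4-dioxane/H2O, rt
Reagents that add atoms: sodium periodate, [Na+].[O-]I(=O)(=O)=O (with catalytic OsO4, O=[Os](=O)(=O)=O; source of the oxygen of the aldehyde made from the vinyl group)
Why: Lemieux–Johnson cleavage of the vinyl group and periodate glycol cleavage in one flask should unveil both aldehydes; the C7a-bound formyl group is caught by the cis CH2OH as a six-membered lactol, while the C3a-bound formyl group (trans to the CH2OH) stays free.

Step 11
Reactants: 9 tert-butyldimethyl{[(3E,5S)-4-methyl-2-methylidene-5,6-bis(4,4,5,5-tetramethyl-1,3,2-dioxaborolan-2-yl)hex-3-en-1-yl]oxy}silane; 17 lactol form of (2R,3R,4S)-4-(hydroxymethyl)-5-oxooxolane-2,3-dicarbaldehyde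
Product: 20 (3S,3aS,4S,5S,6S,7S,7aR)-5-[3-(tert-butyldimethylsilyloxy)prop-1-en-2-yl]-6-ethenyl-4,7-dihydroxy-3-(hydroxymethyl)-6-methylhexahydro-1-benzofuran-2(3H)-one, via (Z)-allylboronate borate 18 (not isolated), via bis(pinacol borate) 19 (not isolated)
Conditions: toluene, 4 Å molecular sieves, rt then 70 °C; aq. NaHCO3/D-sorbitol work-up
Reagents that add atoms: none
Why: The secondary allylboronate of 9 should add through its γ-carbon to the only free aldehyde of 17 in a chair Zimmerman–Traxler transition state (bond C4–C5), and the allyl shift leaves the (Z)-configured primary allylboronate 18, whose γ-carbon then adds to the C7 aldehyde released from the lactol (bond C6–C7) and closes the carbocycle by 6-exo-trig carbonyl addition through a bicyclic chair; the closest known reaction type is the tandem double allylboration of 1,4-dicarbonyl compounds with diene-derived allylic 1,2-bis(boronates) to give vinylcyclohexane-1,4-diols. C5 is set by 1,3-chirality transfer from the boron-bearing stereocentre of 9, whose CH2Bpin group should lie pseudoaxial (gauche strain with the pinacolate and A(1,2) strain with the methyl group disfavour the equatorial place), and C4 follows from the E alkene, because its substituent and the aldehyde residue are both equatorial (anti adduct). In the second event the Z geometry of 18 puts the tether carbon C5 axial in the boron-containing six-membered ring, so O7 ends axial, cis to the equatorial vinyl group and trans to the axial methyl group at C6; the absolute sense comes from the carbocycle chair, which the trans-fused lactone locks with the C3a, C7a and C5 substituents equatorial. The step needs site selectivity between the two aldehydes, secured by the lactol that masks the more electrophilic C7 aldehyde until the first C–C bond exists, and Z selectivity in the allyl shift, secured by the α- and β-substituents of 9.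

Step 12
Reactants: 20 (3S,3aS,4S,5S,6S,7S,7aR)-5-[3-(tert-butyldimethylsilyloxy)prop-1-en-2-yl]-6-ethenyl-4,7-dihydroxy-3-(hydroxymethyl)-6-methylhexahydro-1-benzofuran-2(3H)-one
Product: 22 (3aS,4S,5S,6S,7S,7aR)-5-[3-(tert-butyldimethylsilyloxy)prop-1-en-2-yl]-6-ethenyl-4,7-dihydroxy-6-methyl-3-methylidenehexahydro-1-benzofuran-2(3H)-one, via primary mesylate 21 (not isolated)
Conditions: MsCl, Et3N, CH2Cl2, −20 °C; then DBU, 0 °C to rt
Reagents that add atoms: none
Why: Selective sulfonylation of the only primary hydroxyl (both secondary hydroxyls are axial and hindered), followed by E1cB elimination of the β-mesyloxy lactone, should give the α-methylene lactone; closure of O4 onto the new alkene would be a disfavoured 5-endo-trig process.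

Step 13
Reactants: 22 (3aS,4S,5S,6S,7S,7aR)-5-[3-(tert-butyldimethylsilyloxy)prop-1-en-2-yl]-6-ethenyl-4,7-dihydroxy-6-methyl-3-methylidenehexahydro-1-benzofuran-2(3H)-one; 23 angelic acid
Product: 25 (3aS,4S,5S,6S,7S,7aR)-5-[3-(tert-butyldimethylsilyloxy)prop-1-en-2-yl]-6-ethenyl-4-hydroxy-6-methyl-3-methylidene-2-oxooctahydro-1-benzofuran-7-yl (2Z)-2-methylbut-2-enoate, via mixed anhydride 24 (not isolated)
Conditions: 2,4,6-trichlorobenzoyl chloride, Et3N, toluene, rt; then 22, 80 °C
Reagents that add atoms: none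
Why: Yamaguchi esterification without a nucleophilic catalyst should transfer the angeloyl group with its Z geometry intact to O7, which has no syn-axial substituent, in preference to O4, which is flanked by two branched carbons and is syn-axial to the C6 methyl group.

Step 14
Reactants: 25 (3aS,4S,5S,6S,7S,7aR)-5-[3-(tert-butyldimethylsilyloxy)prop-1-en-2-yl]-6-ethenyl-4-hydroxy-6-methyl-3-methylidene-2-oxooctahydro-1-benzofuran-7-yl (2Z)-2-methylbut-2-enoate
Product: 26 (3aS,4S,5S,6S,7S,7aR)-6-ethenyl-4-hydroxy-5-(3-hydroxyprop-1-en-2-yl)-6-methyl-3-methylidene-2-oxooctahydro-1-benzofuran-7-yl (2Z)-2-methylbut-2-enoate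
Conditions: HF·pyridine, pyridine/THF, 0 °C to rt
Reagents that add atoms: none
Why: Buffered fluoride desilylation of a primary silyl ether should leave the angelate and the α-methylene lactone untouched.

Step 15
Reactants: 26 (3aS,4S,5S,6S,7S,7aR)-6-ethenyl-4-hydroxy-5-(3-hydroxyprop-1-en-2-yl)-6-methyl-3-methylidene-2-oxooctahydro-1-benzofuran-7-yl (2Z)-2-methylbut-2-enoate
Product: 27 (3aS,4S,5R,6S,7S,7aR)-6-ethenyl-4-hydroxy-6-methyl-3-methylidene-2-oxo-5-(3-oxoprop-1-en-2-yl)octahydro-1-benzofuran-7-yl (2Z)-2-methylbut-2-enoate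
Conditions: MnO2, CH2Cl2, rt
Reagents that add atoms: none
Why: Allylic oxidation with MnO2 should convert only the primary allylic alcohol into the enal and leave the secondary, non-allylic C4 hydroxyl alone.

## Compound list

1 | 2-bromoprop-2-en-1-ol | C=C(Br)CO | starting material
2 | tert-butyl[(2-bromoprop-2-en-1-yl)oxy]dimethylsilane | C=C(Br)CO[Si](C)(C)C(C)(C)C | intermediate
3 | propyne | CC#C | starting material
4 | tert-butyldimethyl[(2-methylidenepent-3-yn-1-yl)oxy]silane | CC#CC(=C)CO[Si](C)(C)C(C)(C)C | intermediate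
5 | (E)-alkenylzirconocene chloride (Zr on the methyl-bearing carbon, trans to the dienyl residue) | C/C(=C\C(=C)CO[Si](C)(C)C(C)(C)C)[Zr](Cl)(C1C=CC=C1)C1C=CC=C1 | intermediate
6 | tert-butyl{[(3E)-4-bromo-2-methylidenepent-3-en-1-yl]oxy}dimethylsilane | C/C(Br)=C\C(=C)CO[Si](C)(C)C(C)(C)C | intermediate
7 | 2-ethenyl-4,4,5,5-tetramethyl-1,3,2-dioxaborolane | C=CB1OC(C)(C)C(C)(C)O1 | starting material
8 | 2,2',2''-(ethane-1,1,2-triyl)tris(4,4,5,5-tetramethyl-1,3,2-dioxaborolane) | CC1(C)OB(CC(B2OC(C)(C)C(C)(C)O2)B2OC(C)(C)C(C)(C)O2)OC1(C)C | intermediate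
9 | tert-butyldimethyl{[(3E,5S)-4-methyl-2-methylidene-5,6-bis(4,4,5,5-tetramethyl-1,3,2-dioxaborolan-2-yl)hex-3-en-1-yl]oxy}silane | CC1(C)OB(C[C@H](B2OC(C)(C)C(C)(C)O2)/C(C)=C/C(=C)CO[Si](C)(C)C(C)(C)C)OC1(C)C | intermediate
10 | D-gulono-1,4-lactone | O=C1O[C@@H]([C@H](O)CO)[C@@H](O)[C@H]1O | starting material
11 | 5,6-O-isopropylidene-D-gulono-1,4-lactone | O=C1O[C@@H]([C@H]2COC(C)(C)O2)[C@@H](O)[C@H]1O | intermediate
12 | 5,6-O-isopropylidene-2,3-O-thiocarbonyl-D-gulono-1,4-lactone | O=C1O[C@@H]([C@H]2COC(C)(C)O2)[C@H]3OC(=S)O[C@@H]13 | intermediate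
13 | (5R)-5-[(4R)-2,2-dimethyl-1,3-dioxolan-4-yl]furan-2(5H)-one | O=C1C=C[C@@H](O1)[C@H]2COC(C)(C)O2 | intermediate
14 | bromomagnesium enolate of the 4-vinyl lactone (vinyl trans to the dioxolanyl group) | Br[Mg]OC1=C[C@@H](C=C)[C@@H](O1)[C@H]2COC(C)(C)O2 | intermediate
15 | (3S,4R,5R)-5-[(4R)-2,2-dimethyl-1,3-dioxolan-4-yl]-4-ethenyl-3-(hydroxymethyl)oxolan-2-one | OC[C@H]1C(=O)O[C@@H]([C@H]2COC(C)(C)O2)[C@@H]1C=C | intermediate
16 | (3S,4R,5R)-5-[(1R)-1,2-dihydroxyethyl]-4-ethenyl-3-(hydroxymethyl)oxolan-2-one | OC[C@H]1C(=O)O[C@@H]([C@H](O)CO)[C@@H]1C=C | intermediate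
17 | lactol form of (2R,3R,4S)-4-(hydroxymethyl)-5-oxooxolane-2,3-dicarbaldehyde (2-formyl group closed onto the CH2OH as a six-membered hemiacetal, 3-formyl group free) | O=C[C@H]1[C@H]2OC(=O)[C@@H]1COC2O | intermediate
18 | (Z)-allylboronate borate: C4–C5 bond formed, O4 as pinacol borate, lactol intact, CH2Bpin cis to C5 on the new trisubstituted alkene | CC1(C)OB(O[C@@H]([C@@H](C(=C)CO[Si](C)(C)C(C)(C)C)/C(C)=C\CB2OC(C)(C)C(C)(C)O2)[C@H]3[C@H]4OC(=O)[C@@H]3COC4O)OC1(C)C | intermediate
19 | 4,7-bis(pinacol borate) of triol 20 | C=C[C@]1(C)[C@H](OB3OC(C)(C)C(C)(C)O3)[C@@H]2OC(=O)[C@H](CO)[C@H]2[C@@H](OB4OC(C)(C)C(C)(C)O4)[C@H]1C(=C)CO[Si](C)(C)C(C)(C)C | intermediate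
20 | (3S,3aS,4S,5S,6S,7S,7aR)-5-[3-(tert-butyldimethylsilyloxy)prop-1-en-2-yl]-6-ethenyl-4,7-dihydroxy-3-(hydroxymethyl)-6-methylhexahydro-1-benzofuran-2(3H)-one | C=C[C@]1(C)[C@H](O)[C@@H]2OC(=O)[C@H](CO)[C@H]2[C@@H](O)[C@H]1C(=C)CO[Si](C)(C)C(C)(C)C | intermediate
21 | primary mesylate of 20 | C=C[C@]1(C)[C@H](O)[C@@H]2OC(=O)[C@H](COS(C)(=O)=O)[C@H]2[C@@H](O)[C@H]1C(=C)CO[Si](C)(C)C(C)(C)C | intermediate
22 | (3aS,4S,5S,6S,7S,7aR)-5-[3-(tert-butyldimethylsilyloxy)prop-1-en-2-yl]-6-ethenyl-4,7-dihydroxy-6-methyl-3-methylidenehexahydro-1-benzofuran-2(3H)-one | C=C[C@]1(C)[C@H](O)[C@@H]2OC(=O)C(=C)[C@H]2[C@@H](O)[C@H]1C(=C)CO[Si](C)(C)C(C)(C)C | intermediate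
23 | angelic acid, (2Z)-2-methylbut-2-enoic acid | C/C=C(/C)C(=O)O | starting material
24 | (2Z)-2-methylbut-2-enoic 2,4,6-trichlorobenzoic anhydride | C/C=C(/C)C(=O)OC(=O)c1c(Cl)cc(Cl)cc1Cl | intermediate
25 | (3aS,4S,5S,6S,7S,7aR)-5-[3-(tert-butyldimethylsilyloxy)prop-1-en-2-yl]-6-ethenyl-4-hydroxy-6-methyl-3-methylidene-2-oxooctahydro-1-benzofuran-7-yl (2Z)-2-methylbut-2-enoate | C=C[C@]1(C)[C@H](OC(=O)/C(C)=C\C)[C@@H]2OC(=O)C(=C)[C@H]2[C@@H](O)[C@H]1C(=C)CO[Si](C)(C)C(C)(C)C | intermediate
26 | (3aS,4S,5S,6S,7S,7aR)-6-ethenyl-4-hydroxy-5-(3-hydroxyprop-1-en-2-yl)-6-methyl-3-methylidene-2-oxooctahydro-1-benzofuran-7-yl (2Z)-2-methylbut-2-enoate | C=C[C@]1(C)[C@H](OC(=O)/C(C)=C\C)[C@@H]2OC(=O)C(=C)[C@H]2[C@@H](O)[C@H]1C(=C)CO | intermediate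
27 | (3aS,4S,5R,6S,7S,7aR)-6-ethenyl-4-hydroxy-6-methyl-3-methylidene-2-oxo-5-(3-oxoprop-1-en-2-yl)octahydro-1-benzofuran-7-yl (2Z)-2-methylbut-2-enoate | C=C[C@]1(C)[C@H](OC(=O)/C(C)=C\C)[C@@H]2OC(=O)C(=C)[C@H]2[C@@H](O)[C@H]1C(=C)C=O | target

## Step count and risks

Total: 15 steps. Longest linear sequence: 10 steps (steps 6 to 15, from D-gulono-1,4-lactone).

**Step 11 (key step).** Three things may go wrong:
- The order of the two carbonyl additions may be lost if the lactol opens before the first allylation.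
- The first allylation may leak through the transition state with an equatorial CH2Bpin group, giving the E allylboronate.
- The ring closure may stall, because its chair transition state carries the syn-axial O4/C6-methyl contact that the target itself has.

The fallback separates the two C–C bond formations and sets out from 15 and 9. Ozonolysis of 15 (O3, CH2Cl2/MeOH, −78 °C; Me2S) should give the lactone aldehyde F1 with the dioxolane still in place. Allylboration of F1 with 9 (toluene, 40 °C, aqueous work-up) should give the isolable (Z)-allylboronate F2. Periodic acid (H5IO6, EtOAc, rt) should then cleave the terminal acetonide to the C7 aldehyde, and warming the same flask to 60 °C should close the ring. The fallback rejoins the route at 20.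

**Step 5.** Enantiotopic-group selection may be eroded, or the tris(boronate) may suffer protodeboronation under aqueous KOH before transmetalation. The fallback sets out from 6. Suzuki–Miyaura coupling with (E)-1,2-bis(4,4,5,5-tetramethyl-1,3,2-dioxaborolan-2-yl)ethene (Pd(PPh3)4, K3PO4, THF/H2O) should give the dienylboronate F3. Copper-catalysed enantioselective protoboration of its boron-substituted alkene (CuCl, chiral N-heterocyclic carbene ligand, NaOt-Bu, B2pin2, MeOH, THF) should place the new boron on the carbon next to the diene. The fallback rejoins the route at 9.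

**Step 13.** The angelate may isomerise from Z to E through reversible conjugate addition to the activated acyl donor, acylation of the neopentyl-type axial O7–H may be incomplete, or O4 may be acylated in competition. The fallback builds the Z double bond on the substrate and sets out from 22. Acylation with 2-[bis(2,2,2-trifluoroethoxy)phosphoryl]propanoic acid (DCC, DMAP cat., CH2Cl2) should give the phosphonate ester F4. Still–Gennari olefination with acetaldehyde (KHMDS, 18-crown-6, THF, −78 °C) should then give the angelate. The fallback rejoins the route at 25.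

## Further compounds

F1 | step 11 | (2R,3R,4S)-2-[(4R)-2,2-dimethyl-1,3-dioxolan-4-yl]-4-(hydroxymethyl)-5-oxooxolane-3-carbaldehyde | OC[C@H]1C(=O)O[C@@H]([C@H]2COC(C)(C)O2)[C@@H]1C=O
F2 | step 11 | (Z)-allylboronate mono-adduct with free C4 hydroxyl and intact dioxolane | O[C@@H]([C@@H](C(=C)CO[Si](C)(C)C(C)(C)C)/C(C)=C\CB2OC(C)(C)C(C)(C)O2)[C@H]3[C@H]([C@H]4COC(C)(C)O4)OC(=O)[C@@H]3CO
F3 | step 5 | tert-butyldimethyl{[(3E,5E)-4-methyl-2-methylidene-6-(4,4,5,5-tetramethyl-1,3,2-dioxaborolan-2-yl)hexa-3,5-dien-1-yl]oxy}silane | CC1(C)OB(/C=C/C(C)=C/C(=C)CO[Si](C)(C)C(C)(C)C)OC1(C)C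
F4 | step 13 | 7-O-{2-[bis(2,2,2-trifluoroethoxy)phosphoryl]propanoyl} ester of 22 | C=C[C@]1(C)[C@H](OC(=O)C(C)P(=O)(OCC(F)(F)F)OCC(F)(F)F)[C@@H]2OC(=O)C(=C)[C@H]2[C@@H](O)[C@H]1C(=C)CO[Si](C)(C)C(C)(C)C
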